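The route rests on cutting the bond between C2' of ring B and C1'' of the geranyl chain. This divides the target into an intact (2S)-flavanone and a C10 allyl cation equivalent. The key step is a Friedel–Crafts geranylation catalysed by an aromatic prenyltransferase, copying the presumed biosynthesis. It joins both halves in one operation on an unprotected substrate and leaves the E-alkene and C2 untouched. It exploits O3'–H of ring B, the only free, non-chelated phenol. Of its two ortho carbons, C4' is blocked by OMe, which leaves C2'. The precursor is (2S)-7-O-methylhesperetin, made from chiral-pool (2S)-hesperetin. A final 3'-O-methylation completes the target.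

Key step: step 2

Assumption: (2S)-hesperetin is bought as the single enantiomer and C2 of the target is inherited from it; because some commercial lots are partly racemised, its enantiomeric purity is checked on a chiral phase before step 1.
Numbering: flavanone numbering (ring A C5–C8, ring C O1–C4, ring B C1'–C6'), geranyl C1''–C10''.

Step 1
Reactants: 1 (2S)-hesperetin, (2S)-5,7-dihydroxy-2-(3-hydroxy-4-methoxyphenyl)chroman-4-one
Product: 2 (2S)-7-O-methylhesperetin, (2S)-5-hydroxy-2-(3-hydroxy-4-methoxyphenyl)-7-methoxychroman-4-one
Conditions: TMSCHN2 (1.0 equiv, slow addition), toluene/MeOH, 0 °C to rt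
Reagents that add atoms: (trimethylsilyl)diazomethane, C[Si](C)(C)C=[N+]=[N-]
Why: O-methylation of a phenol by a diazoalkane is gated by proton transfer, so one equivalent should be consumed by the 7-OH (a vinylogous acid para to C4=O and the most acidic of the three) while the chelated 5-OH and the ordinary 3'-OH stay free, and the base-free medium avoids retro-oxa-Michael opening of ring C, so the (2S) centre inherited from 1 is kept.

Step 2
Reactants: 2 (2S)-7-O-methylhesperetin; 3 (E)-geranyl diphosphate, triammonium salt
Product: 4 (2S)-2'-geranyl-7-O-methylhesperetin, (2S)-2-{2-[(2E)-3,7-dimethylocta-2,6-dien-1-yl]-3-hydroxy-4-methoxyphenyl}-5-hydroxy-7-methoxychroman-4-one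
Conditions: soluble ABBA-fold aromatic prenyltransferase (geranyl-accepting NphB-type variant selected for C2' attack), MgCl2, HEPES pH 7.5, 5% DMSO, 30 °C
Reagents that add atoms: none
Why: Proposed new method: Inside the hydrophobic barrel of the enzyme the Mg2+-bound diphosphate of 3 ionises to a geranyl cation/diphosphate ion pair, C2' of ring B of 2 attacks its C1 (enzymatic Friedel–Crafts alkylation), and an active-site base or water takes H2' from the arenium ion to restore aromaticity. The closest known reaction type is the C-prenylation of flavanones by soluble ABBA aromatic prenyltransferases, established for C-geranylation at ring A and for C-dimethylallylation of ring B ortho to a phenol; what is new is geranyl transfer to C2' of a 3'-hydroxyflavanone, for which naturally occurring 2'-geranylflavanones imply an enzyme but none is characterised, so the catalyst has to come from screening promiscuous wild types followed by active-site mutagenesis. No ring is closed and no stereocentre is formed: C2 is remote and should be configurationally stable at pH 7.5, and the E geometry of C2''=C3'' is carried over from 3 because the held allyl cation is captured at C1 before it can rotate or collapse at C3. The step needs ring B over the intrinsically more nucleophilic C6/C8 of ring A, C- over O-alkylation, C2' over C6', and C1 over C3 of the donor. The substrate is built to help: O7 is capped and O5–H is locked to C4=O, so O3'–H is the only phenol that can be hydrogen-bonded or deprotonated to activate a ring, and of its two ortho carbons C4' carries OMe, which leaves C2' as the only ortho site. The remaining discrimination (C2' against the para carbon C6' and against O3') has to be supplied by the pocket, which is the risk of the step.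

Step 3
Reactants: 4 (2S)-2'-geranyl-7-O-methylhesperetin
Product: 5 target, (2S)-2-{2-[(2E)-3,7-dimethylocta-2,6-dien-1-yl]-3,4-dimethoxyphenyl}-5-hydroxy-7-methoxychroman-4-one
Conditions: TMSCHN2 (3 equiv), iPr2NEt, MeCN/MeOH, rt
Reagents that add atoms: (trimethylsilyl)diazomethane, C[Si](C)(C)C=[N+]=[N-]
Why: Amine-assisted diazoalkane O-methylation of phenols should convert the free, if ortho-flanked, 3'-OH, whereas the 5-OH is held in the six-membered hydrogen bond to C4=O and is classically inert to diazomethane, and the isolated alkenes, the aryl ketone and C2 (no strong base, no heat) are not touched.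

Compound list
1 | (2S)-hesperetin | Oc1cc(O)c2c(c1)O[C@H](c1ccc(OC)c(O)c1)CC2=O | starting material
2 | (2S)-7-O-methylhesperetin (5,3'-dihydroxy-7,4'-dimethoxyflavanone) | COc1cc(O)c2c(c1)O[C@H](c1ccc(OC)c(O)c1)CC2=O | intermediate
3 | (E)-geranyl diphosphate, triammonium salt | CC(C)=CCC/C(C)=C/COP(=O)([O-])OP(=O)([O-])[O-].[NH4+].[NH4+].[NH4+] | starting material
4 | (2S)-2'-geranyl-5,3'-dihydroxy-7,4'-dimethoxyflavanone | COc1cc(O)c2c(c1)O[C@H](c1ccc(OC)c(O)c1C/C=C(\C)CCC=C(C)C)CC2=O | intermediate
5 | (2S)-2'-geranyl-5-hydroxy-7,3',4'-trimethoxyflavanone | COc1cc(O)c2c(c1)O[C@H](c1ccc(OC)c(OC)c1C/C=C(\C)CCC=C(C)C)CC2=O | target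

Total step count: 3. Longest linear sequence: 3 steps (1 → 2 → 4 → 5).

Steps most likely to fail

1. Step 2 (Proposed new method). What may go wrong: the geranyl cation is delivered to ring A, to O3' or to C6' instead of C2', or turnover is too slow for preparative use. The fallback uses known chemistry, sets out from 2 and comes back at 4.
   - Commercial linalool is converted (n-BuLi, ClCO2Me, THF) into linalyl methyl carbonate F1.
   - Pd(PPh3)4 in THF at 0 °C joins it to O3' of 2 at the more substituted allyl terminus (Tsuji–Trost O-allylation) to give the tertiary 3'-O-linalyl ether F2.
   - Heating in toluene, or catalytic Eu(fod)3 in CHCl3, then triggers an aromatic Claisen rearrangement. It can rearomatise only through C2' because C4' bears OMe, so it makes the same C2'–C1'' bond.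
   - The C2''=C3'' geometry is set in the chair transition state with little bias, so 4 has to be separated from the 2'-neryl isomer F3 on AgNO3-impregnated silica.

2. Step 3. What may go wrong: alkylation of the doubly ortho-flanked O3' is slow, so long exposure lets the chelated O5 be methylated as well. The fallback sets out from 4 and comes back at 5, and it asks for no discrimination between the hydroxyls.
   - Both hydroxyls are methylated under neutral conditions by a Mitsunobu reaction (excess MeOH, PPh3, DIAD, THF) to give the 5,7,3',4'-tetramethyl ether F4.
   - MgI2·OEt2 (toluene/Et2O, 50 °C) then removes only the 5-O-methyl group, because only this ether oxygen can chelate magnesium together with C4=O.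

3. Step 1. What may go wrong: the 7- and 3'-hydroxyls are not fully discriminated (double methylation), or proton transfer to the diazoalkane is sluggish. The fallback sets out from 1 and comes back at 2.
   - The methyl group is delivered by a SAM-dependent flavonoid 7-O-methyltransferase (naringenin 7-O-methyltransferase class) with S-adenosylmethionine in pH 7.5 buffer at 30 °C.
   - The site is then fixed by the enzyme pocket and not by relative acidity.
   - This fallback makes no new compound (F0).

Further compounds
F1 | step 2 | linalyl methyl carbonate (racemic) | C=CC(C)(CCC=C(C)C)OC(=O)OC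
F2 | step 2 | (2S)-3'-O-linalyl ether of 2 (both epimers at the ether carbon) | COc1cc(O)c2c(c1)O[C@H](c1ccc(OC)c(OC(C)(C=C)CCC=C(C)C)c1)CC2=O
F3 | step 2 | (2S)-2'-neryl-5,3'-dihydroxy-7,4'-dimethoxyflavanone (Z isomer of 4) | COc1cc(O)c2c(c1)O[C@H](c1ccc(OC)c(O)c1C/C=C(/C)CCC=C(C)C)CC2=O
F4 | step 3 | (2S)-2'-geranyl-5,7,3',4'-tetramethoxyflavanone | COc1cc(OC)c2c(c1)O[C@H](c1ccc(OC)c(OC)c1C/C=C(\C)CCC=C(C)C)CC2=O
F0 | step 1 | none | none
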